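## Structural features

The target is a cyclopent-2-enone (ring A: C1 the carbonyl carbon, C2 the methoxy-bearing and C3 the aryl-bearing alkene carbon, then C4 and C5) whose C4 is also the spiro carbon of an oxirane (ring B: C4, O, CH2), so the skeleton is a 1-oxaspiro[2.4]hept-6-en-5-one. Two 4-hydroxyphenyl rings are attached, one to C3 and one to the quaternary carbon C5, and C2 and C5 each carry a methoxy group. C4 and C5 are neighbouring, fully substituted stereocentres, (3R,4R) in spiro numbering; the oxirane oxygen lies on the face of ring A opposite to the C5 methoxy group and on the same face as the C5 aryl ring. Because neither centre bears hydrogen, they cannot epimerise, but they also cannot be corrected once the C4–C5 bond exists. The fragile parts are the oxirane (allylic to the enone through C2=C3–C4–O and acid-sensitive), the 2-methoxyenone, and the phenols, whose phenoxides are para to the benzylic C5–OMe bond and would deactivate any aryl ketone used earlier. The real difficulty is the bond between the two crowded carbons C4 and C5 with control of both configurations, not ring A or ring B, which follow from ordinary carbonyl and halohydrin chemistry. The key step uses the fact that C5 carries OMe, an aryl group and the C1 acyl carbon, the pattern of an aryl(acyl)carbene carbon that has taken up an alcohol, while C4 is at the oxidation level of a ketone flanked by the C3 aryl ketone and the oxirane CH2, that is, the central carbonyl of a chloromethyl 1,2-diketone.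

## Logic of the disconnections

18 to 17: the two phenolic O–H bonds are cut back to aryl O–Si bonds. A free phenol para to the aryl ketone would be deprotonated during the base-mediated ring closure and switch that carbonyl off, and silicon can be removed at the end by buffered fluoride without acid. The skeleton is unchanged; the gain is a base-tolerant substrate. The forward step must cleave two O–Si bonds without opening the oxirane or leaving phenoxides in solution.

17 to 14: the C2=C3 double bond and the oxirane O–CH2 bond are cut. C2 is alpha to the C1 carbonyl and C3 is a former aryl ketone carbon (aldol condensation), and the oxirane is the closed form of a chlorohydrin whose oxygen already sits on C4. Both rings disappear and acyclic 14 remains; its (2R,3R) centres correspond atom for atom to (3R,4R) of 18 and are not touched by the ring-forming chemistry. The forward step must close the oxirane before the tertiary alkoxide can fragment by retro-aldol cleavage of C4–C5, and it must keep the aryl silyl ethers, so an aprotic carbonate is used instead of methanolic base.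

14 to 6, 12 and 11: the C5–OMe bond and the C4–C5 bond are cut. C5 has the substituents of the carbene carbon of 6 after capture of 12, and C4 is the chloromethyl-flanked carbonyl carbon of 11. This is the largest simplification of the route: both stereocentres and the central bond vanish and three achiral pieces remain. The forward step must trap the ylide faster than it collapses by proton shift, must choose the alkyl-flanked carbonyl of 11, and must set two configurations under control of a chiral acid.

6 to 5: the C=N2 bond is cut. The benzylic methylene of 5 is activated by both the aryl ring and the carbonyl, so diazo transfer can be directed there. The forward step must not touch the less acidic OCH2 position.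

5 to 4: the C=O bond is traced to a secondary C–OH. This is done because 4 is the direct product of an epoxide opening; the carbinol centre is transient, so racemic material suffices. The forward step is a neutral oxidation.

4 to 1 and 2 (through 3): the aryl–CH2 bond is cut. Both partners are catalogue compounds, and the sequence avoids an ester acylation and decarboxylation whose hot halide conditions would endanger the aryl silyl ether. The forward step must attack the unsubstituted oxirane carbon, which copper catalysis secures.

11 to 10: the two C=O bonds are traced to a C≡C bond. This replaces a homologation of an arylglyoxylic acid chloride with diazomethane by an oxidation, which removes the most hazardous reagent from the plan. The forward step must stop at the diketone and spare the CH2Cl group.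

10 to 9: the C–Cl bond is traced to a primary propargylic C–OH. The chloride is introduced late so that it is not exposed to palladium and amine. The forward step must be neutral.

9 to 7 and 8: the aryl–alkyne bond is cut, leaving two commercial materials. The forward step is a standard cross-coupling of an aryl iodide.

## Other disconnections considered

Alternative 1: The cut is again the C4–C5 bond, but made by a 1,2-shift inside a six-membered cyclohexenetrione A2 in which C5 is already quaternary. Forward, methoxide (NaOMe or Mg(OMe)2) adds to the carbonyl between C5 and the future C4, C5 migrates to the neighbouring carbonyl carbon, and the attacked carbon leaves the ring as the methyl ester of A1 (benzilic ester-type ring contraction).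
- In favour: the carbon skeleton comes from a terphenylquinone-type precursor, the rearrangement type is well established, ring A and the C4–C5 bond form together, and C5 migrates with retention while C4 is set relative to it.
- Against: the absolute configuration must be introduced when A2 is made, by an oxidative methoxylation for which no dependable reagent control is apparent. Methoxide can choose among three carbonyls and two migrating bonds. After the key step the ester must be reduced to CH2OH beside the C1 ketone and the enone and then activated for oxirane closure. The allyl ethers would finally be removed with zerovalent palladium next to an ionisable allylic oxirane.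
- Comparison: on ring construction this plan is the better one, since the key step itself closes ring A. On making the crowded C4–C5 bond an intramolecular shift is at least the equal of an intermolecular aldol addition. On absolute stereocontrol and on the number of operations after the key step (two in the chosen plan) it is the weaker.

Alternative 2: The cut is at the C4–O and C5–O bonds, traced to one oxirane in A3 and from there to the C4=C5 double bond of the stereodefined tetrasubstituted allylic alcohol A4. Forward, Ti(OiPr)4, a dialkyl tartrate and t-BuOOH epoxidise A4 to A3. Then 12 opens the oxirane at benzylic C5 with inversion, both 1,1-disubstituted alkenes are ozonised, and aldol condensation and oxirane closure through a primary sulfonate follow.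
- In favour: the absolute sense is predictable from the tartrate and the relative configuration is locked by the alkene geometry. On predictability of absolute configuration this is the better plan, and on setting both centres in one operation it is the equal.
- Against: a tetrasubstituted alkene flanked by an aryl ring and two further alkenes should be a slow substrate for the titanium tartrate system, and A4 itself requires a stereoselective tetrasubstituted alkene synthesis. C5 of A3 is benzylic to a 4-silyloxyphenyl ring and allylic, so its opening should have carbocation character and inversion cannot be relied on. A3 is a divinyl oxirane that may rearrange under Lewis acid.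
- Comparison: mechanistically the stereochemistry is created more securely but then put at risk in the next step. In step economy it is the longer plan (methanolysis, double ozonolysis, condensation, sulfonylation and closure, deprotection, plus a linear route to A4), against two three-step branches and two steps after the key step here.

Alternative 3: The cuts are C3–C4, C5–C1 and C1–C2, which dissolve ring A into the aryl ynol ether A6, propadiene A7 and carbon monoxide A8. Forward, the Co2(CO)6 complex of A6 reacts with A7 under amine N-oxide promotion to give the cross-conjugated 4-methylenecyclopentenone A5 (intermolecular allenic Pauson–Khand reaction).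
- In favour: three bonds and ring A arise in one step from three trivial components, the C2 methoxy and C3 aryl groups are in place, and the exocyclic methylene is the precursor of the oxirane. On convergence it is the equal of the chosen three-component step, and on ring construction it is the better.
- Against: the regiochemistry must be right twice (methoxy alpha and aryl beta to the carbonyl; methylene at C4 and not at C5), and intermolecular allene cycloadditions are prone to isomer mixtures. Above all, A5 contains neither stereocentre. C5 would still have to be arylated and methoxylated to a quaternary centre with absolute control, and the methylene epoxidised on the correct face under the influence of C5 alone.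
- Comparison: the chosen plan pays for ring A with one extra condensation but creates the hardest bond and both stereocentres catalytically in one step. Here those elements are postponed to several later stereochemistry-bearing operations, so step economy and stereochemical security favour the chosen plan. Hazard is comparable (A8 and A7 as gases there, a diazo compound here).

Key step: step 7

Assumption: the sense of induction of the phosphoric acid cannot be assigned with certainty for this untested substrate pair; both antipodes are commercial, and the one that delivers (2R,3R)-14 is fixed by a first correlation.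

Step 1
Reactants: 1 (4-bromophenoxy)(tert-butyl)dimethylsilane; 2 2-(methoxymethyl)oxirane (racemic glycidyl methyl ether)
Product: 4 1-[4-(tert-butyldimethylsilyloxy)phenyl]-3-methoxypropan-2-ol (racemic), via arylmagnesium bromide 3 (not isolated)
Conditions: Mg, THF, 45 °C; then CuI (10 mol %), 2, −30 → 0 °C; H2O
Reagents that add atoms: none
Why: Grignard formation followed by copper-catalysed SN2 opening of the terminal epoxide at its unsubstituted carbon should give the secondary alcohol; the aryl silyl ether and the methyl ether are inert, and the carbinol centre is removed in step 2, so racemic material is sufficient.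

Step 2
Reactants: 4 1-[4-(tert-butyldimethylsilyloxy)phenyl]-3-methoxypropan-2-ol
Product: 5 1-[4-(tert-butyldimethylsilyloxy)phenyl]-3-methoxypropan-2-one
Conditions: Dess–Martin periodinane, CH2Cl2, 0 °C → rt
Reagents that add atoms: none
Why: Periodinane oxidation of a secondary alcohol to the ketone under near-neutral conditions; the aryl silyl ether tolerates the acetic acid released and no stereocentre is at stake.

Step 3
Reactants: 5 1-[4-(tert-butyldimethylsilyloxy)phenyl]-3-methoxypropan-2-one
Product: 6 1-diazo-1-[4-(tert-butyldimethylsilyloxy)phenyl]-3-methoxypropan-2-one
Conditions: p-ABSA, DBU, MeCN (dry), 0 °C → rt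
Reagents that add atoms: 4-acetamidobenzenesulfonyl azide (p-ABSA), CC(=O)Nc1ccc(cc1)S(=O)(=O)N=[N+]=[N-]
Why: Regitz diazo transfer; DBU deprotonates the benzylic methylene, which is far more acidic than the OCH2 position, so the diazo group should enter only next to the aryl ring, and dry conditions preserve the aryl silyl ether.

Step 4
Reactants: 7 tert-butyl(4-iodophenoxy)dimethylsilane; 8 prop-2-yn-1-ol
Product: 9 3-[4-(tert-butyldimethylsilyloxy)phenyl]prop-2-yn-1-ol
Conditions: Pd(PPh3)2Cl2 (2 mol %), CuI (4 mol %), Et3N, THF, rt
Reagents that add atoms: none
Why: Sonogashira coupling of an aryl iodide with a terminal alkyne; the free primary alcohol and the silyl ether are tolerated at room temperature.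

Step 5
Reactants: 9 3-[4-(tert-butyldimethylsilyloxy)phenyl]prop-2-yn-1-ol
Product: 10 tert-butyl[4-(3-chloroprop-1-yn-1-yl)phenoxy]dimethylsilane
Conditions: PPh3, NCS, THF, 0 °C → rt
Reagents that add atoms: N-chlorosuccinimide, O=C1CCC(=O)N1Cl
Why: Appel-type chlorination; the alkoxyphosphonium salt of the primary propargylic alcohol is displaced by chloride in an SN2 reaction under neutral conditions that leave alkyne and silyl ether untouched.

Step 6
Reactants: 10 tert-butyl[4-(3-chloroprop-1-yn-1-yl)phenoxy]dimethylsilane
Product: 11 3-chloro-1-[4-(tert-butyldimethylsilyloxy)phenyl]propane-1,2-dione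
Conditions: KMnO4, NaHCO3, MgSO4, acetone/H2O, 0 °C → rt
Reagents that add atoms: potassium permanganate, [K+].[O-][Mn](=O)(=O)=O
Why: Buffered permanganate oxidation of an internal alkyne to the 1,2-diketone through a cyclic manganate ester; at near-neutral pH the arene, the silyl ether and the primary chloride should survive, and any hydrate of 11 is removed by azeotropic drying before step 7.

Step 7
Reactants: 6 1-diazo-1-[4-(tert-butyldimethylsilyloxy)phenyl]-3-methoxypropan-2-one; 11 3-chloro-1-[4-(tert-butyldimethylsilyloxy)phenyl]propane-1,2-dione; 12 methanol
Product: 14 (2R,3R)-2-(chloromethyl)-2-hydroxy-3,5-dimethoxy-1,3-bis[4-(tert-butyldimethylsilyloxy)phenyl]pentane-1,4-dione, via oxonium ylide 13 (not isolated)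
Conditions: Rh2(OAc)4 (2 mol %), 3,3'-bis(triphenylsilyl)-1,1'-binaphthalene-2,2'-diyl hydrogen phosphate (10 mol %, the antipode that gives (2R,3R)-14), 4 Å MS, CH2Cl2, −20 °C; 11 (1.0 equiv), 12 (1.2 equiv), 6 (1.5 equiv) added over 2 h
Reagents that add atoms: none
Why: Rh2(OAc)4 decomposes 6 to a donor/acceptor rhodium carbenoid, which 12 attacks to give the oxonium ylide 13 (in equilibrium with its rhodium enolate and free enol). Before the ylide collapses by 1,2-proton shift, its nucleophilic carbon adds to the acid-activated, chloromethyl-flanked carbonyl of 11, forming the bond between the two fully substituted carbons and, together with the C–OMe bond just made, both stereocentres of 14. The closest known reaction type is the Rh2(OAc)4/chiral phosphoric acid co-catalysed three-component aldol-type trapping of alcohol-derived oxonium ylides of aryl diazo compounds by activated carbonyl compounds. No ring is closed. Both new stereocentres are controlled by the phosphoric acid, which is expected to bind the enol O–H through its P=O oxygen and the diketone carbonyl through its P–OH in one cyclic array, so that one face of each partner is exposed; with the carbonyl oxygen held gauche to the enol carbon and the aroyl group of 11 anti to the enol aryl ring, the like (2R,3R) relative configuration results. The step needs chemoselectivity for trapping over O–H insertion, which the high electrophilicity of a 1,2-dione carbonyl bearing an alpha-chlorine, slow addition of 6 and low temperature should provide, and regioselectivity for the alkyl-flanked carbonyl, which the donor 4-silyloxyphenyl group secures by deactivating the aryl ketone. Intramolecular C–H insertion of the carbenoid into its own OCH3 group should be slower than capture by the alcohol present from the start.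

Step 8
Reactants: 14 (2R,3R)-2-(chloromethyl)-2-hydroxy-3,5-dimethoxy-1,3-bis[4-(tert-butyldimethylsilyloxy)phenyl]pentane-1,4-dione
Product: 17 (3R,4R)-4,7-bis[4-(tert-butyldimethylsilyloxy)phenyl]-4,6-dimethoxy-1-oxaspiro[2.4]hept-6-en-5-one, via epoxy diketone 15 (not isolated), via spirocyclic aldol 16 (not isolated)
Conditions: Cs2CO3, 4 Å MS, MeCN (dry), 0 °C; then 40 °C
Reagents that add atoms: none
Why: The tertiary alkoxide closes the oxirane by 3-exo-tet SN2 displacement of chloride (Thorpe–Ingold accelerated, carbinol oxygen retained), then the only enolisable position, the methoxymethyl group, adds to the aryl ketone in a 5-(enolexo)-exo-trig aldol reaction and E1cB dehydration gives the conjugated 2-methoxyenone. The aprotic carbonate keeps the aryl silyl ethers, so the aryl ketone stays electrophilic, and the low starting temperature favours ring closure over entropically driven retro-aldol fragmentation. Neither stereocentre bears hydrogen or takes part in a bond change at carbon, so both configurations are carried through.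

Step 9
Reactants: 17 (3R,4R)-4,7-bis[4-(tert-butyldimethylsilyloxy)phenyl]-4,6-dimethoxy-1-oxaspiro[2.4]hept-6-en-5-one
Product: 18 (3R,4R)-4,7-bis(4-hydroxyphenyl)-4,6-dimethoxy-1-oxaspiro[2.4]hept-6-en-5-one
Conditions: TBAF, AcOH (1:1), THF, 0 °C
Reagents that add atoms: none
Why: Fluoride cleaves the two aryl O–Si bonds; acetic acid protonates each phenoxide as it forms, so the oxirane, the enone and the benzylic methoxy group are not exposed to base, and the stereocentres are untouched.

## Compound list

1 | (4-bromophenoxy)(tert-butyl)dimethylsilane | CC(C)(C)[Si](C)(C)Oc1ccc(Br)cc1 | starting material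
2 | 2-(methoxymethyl)oxirane (glycidyl methyl ether, racemic) | COCC1CO1 | starting material
3 | [4-(tert-butyldimethylsilyloxy)phenyl]magnesium bromide | CC(C)(C)[Si](C)(C)Oc1ccc([Mg]Br)cc1 | intermediate
4 | 1-[4-(tert-butyldimethylsilyloxy)phenyl]-3-methoxypropan-2-ol (racemic) | COCC(O)Cc1ccc(O[Si](C)(C)C(C)(C)C)cc1 | intermediate
5 | 1-[4-(tert-butyldimethylsilyloxy)phenyl]-3-methoxypropan-2-one | COCC(=O)Cc1ccc(O[Si](C)(C)C(C)(C)C)cc1 | intermediate
6 | 1-diazo-1-[4-(tert-butyldimethylsilyloxy)phenyl]-3-methoxypropan-2-one | COCC(=O)C(=[N+]=[N-])c1ccc(O[Si](C)(C)C(C)(C)C)cc1 | intermediate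
7 | tert-butyl(4-iodophenoxy)dimethylsilane | CC(C)(C)[Si](C)(C)Oc1ccc(I)cc1 | starting material
8 | prop-2-yn-1-ol | OCC#C | starting material
9 | 3-[4-(tert-butyldimethylsilyloxy)phenyl]prop-2-yn-1-ol | OCC#Cc1ccc(O[Si](C)(C)C(C)(C)C)cc1 | intermediate
10 | tert-butyl[4-(3-chloroprop-1-yn-1-yl)phenoxy]dimethylsilane | ClCC#Cc1ccc(O[Si](C)(C)C(C)(C)C)cc1 | intermediate
11 | 3-chloro-1-[4-(tert-butyldimethylsilyloxy)phenyl]propane-1,2-dione | O=C(CCl)C(=O)c1ccc(O[Si](C)(C)C(C)(C)C)cc1 | intermediate
12 | methanol | CO | starting material
13 | oxonium ylide from the carbenoid of 6 and methanol, 1-[4-(tert-butyldimethylsilyloxy)phenyl]-3-methoxy-1-(methyloxonio)-2-oxopropan-1-ide (rhodium-associated, in equilibrium with its enol) | COCC(=O)[C-](c1ccc(O[Si](C)(C)C(C)(C)C)cc1)[OH+]C | intermediate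
14 | (2R,3R)-2-(chloromethyl)-2-hydroxy-3,5-dimethoxy-1,3-bis[4-(tert-butyldimethylsilyloxy)phenyl]pentane-1,4-dione | O=C(c1ccc(O[Si](C)(C)C(C)(C)C)cc1)[C@@](O)(CCl)[C@](OC)(c1ccc(O[Si](C)(C)C(C)(C)C)cc1)C(=O)COC | intermediate
15 | (1R)-1-{(2R)-2-[4-(tert-butyldimethylsilyloxy)benzoyl]oxiran-2-yl}-1,3-dimethoxy-1-[4-(tert-butyldimethylsilyloxy)phenyl]propan-2-one | O=C(c1ccc(O[Si](C)(C)C(C)(C)C)cc1)[C@@]1(CO1)[C@](OC)(c1ccc(O[Si](C)(C)C(C)(C)C)cc1)C(=O)COC | intermediate
16 | (3S,4R)-7-hydroxy-4,6-dimethoxy-4,7-bis[4-(tert-butyldimethylsilyloxy)phenyl]-1-oxaspiro[2.4]heptan-5-one (C6 and C7 not defined; same spatial arrangement at C3 and C4 as in 15, the C3 descriptor changes by ranking only) | COC1C(O)(c2ccc(O[Si](C)(C)C(C)(C)C)cc2)[C@@]2(CO2)[C@](OC)(c2ccc(O[Si](C)(C)C(C)(C)C)cc2)C1=O | intermediate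
17 | (3R,4R)-4,7-bis[4-(tert-butyldimethylsilyloxy)phenyl]-4,6-dimethoxy-1-oxaspiro[2.4]hept-6-en-5-one | COC1=C(c2ccc(O[Si](C)(C)C(C)(C)C)cc2)[C@@]2(CO2)[C@](OC)(c2ccc(O[Si](C)(C)C(C)(C)C)cc2)C1=O | intermediate
18 | (3R,4R)-4,7-bis(4-hydroxyphenyl)-4,6-dimethoxy-1-oxaspiro[2.4]hept-6-en-5-one | COC1=C(c2ccc(O)cc2)[C@@]2(CO2)[C@](OC)(c2ccc(O)cc2)C1=O | target

## Step count and least certain steps

Total: 9 steps (steps 1–3 and 4–6 run in parallel, then steps 7–9). Longest linear sequence: 6 steps (1 to 4, 5, 6, 14, 17, 18; the branch from 7 is equally long).

Step 7 (key step). The most likely failure is collapse of the oxonium ylide by 1,2-proton shift before the carbon–carbon bond forms, or poor facial discrimination while two fully substituted carbons are joined. The addition is intermolecular and sterically demanding, and any background addition not bound to the acid would be unselective. The fallback is a two-component sequence that sets out from 6 and returns at 14.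
- Decomposition of 6 by Rh2(OAc)4 in the presence of excess 12, without acid or diketone, should give the racemic insertion product 1-[4-(tert-butyldimethylsilyloxy)phenyl]-1,3-dimethoxypropan-2-one F1, whose stereocentre is erased in the next operation.
- Soft enolisation with TMSOTf/Et3N toward the more acidic benzylic position gives the silyl enol ether tert-butyl{4-[1,3-dimethoxy-2-(trimethylsilyloxy)prop-1-en-1-yl]phenoxy}dimethylsilane F2.
- A Mukaiyama aldol addition of F2 to 11 follows, catalysed by the divalent copper Lewis acid formed from Cu(OTf)2 and (R,R)-tert-butyl-bis(oxazoline). This catalyst chelates both carbonyl oxygens of 11 and exposes the less hindered, chloromethyl-flanked carbonyl. It should give the silyl-transferred adduct (2R,3R)-2-(chloromethyl)-3,5-dimethoxy-1,3-bis[4-(tert-butyldimethylsilyloxy)phenyl]-2-(trimethylsilyloxy)pentane-1,4-dione F3.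
- Citric acid in methanol frees the tertiary alcohol and returns 14. The ligand antipode is chosen in the same way as for the acid.

Step 8. The most likely failure is retro-aldol fragmentation of the tertiary alkoxide of 14 across the C4–C5 bond in competition with oxirane closure; recombination of the fragments would erase the stereochemistry. A second danger is loss of the aryl silyl groups before the aldol addition, after which the 4-oxidophenyl ketone no longer accepts the enolate. The fallback builds the ring first and the oxirane last; it sets out from 14 and returns at 18.
- The tertiary hydroxyl is capped with TMSOTf/2,6-lutidine to give the trimethylsilyl ether F3 (the compound already described under step 7), which cannot form the alkoxide.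
- Cs2CO3 in MeCN then effects the aldol condensation to (4S,5R)-4-(chloromethyl)-2,5-dimethoxy-3,5-bis[4-(tert-butyldimethylsilyloxy)phenyl]-4-(trimethylsilyloxy)cyclopent-2-en-1-one F4.
- Excess TBAF in THF at 0 °C removes all three silyl groups, and the C4 alkoxide set free closes the oxirane on the chloromethyl group to give 18 directly. In the ring of F4 the C4–C5 bond lies in the plane of the C1 carbonyl, so the retro-aldol pathway lacks orbital overlap.

Step 6. The most likely failure is over-oxidation with cleavage between the two carbonyl carbons to the arylcarboxylic acid, or displacement of the doubly activated chloride in the aqueous buffer. The fallback sets out from 1 (through 3) and returns at 11.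
- Copper-catalysed opening of epichlorohydrin by 3 gives 1-chloro-3-[4-(tert-butyldimethylsilyloxy)phenyl]propan-2-ol F5.
- Periodinane oxidation gives 1-chloro-3-[4-(tert-butyldimethylsilyloxy)phenyl]propan-2-one F6.
- Riley oxidation with SeO2 in wet dioxane oxidises the benzylic methylene, the more readily enolised alpha-position, to the diketone 11.

Step 9. The most likely failure is that fluoride generates phenoxides faster than the buffer protonates them. The phenoxide on the C5 aryl ring can expel the benzylic methoxy group through a quinone methide, and fluoride or acetate can open the oxirane. The fallback avoids fluoride and base at the end; it sets out from 14 and returns at 18.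
- Acidic desilylation with HF·pyridine in THF, harmless before the oxirane exists, gives (2R,3R)-2-(chloromethyl)-2-hydroxy-1,3-bis(4-hydroxyphenyl)-3,5-dimethoxypentane-1,4-dione F7.
- Ac2O/pyridine acetylates the two phenols only (the tertiary hydroxyl is too hindered) to give (2R,3R)-1,3-bis(4-acetoxyphenyl)-2-(chloromethyl)-2-hydroxy-3,5-dimethoxypentane-1,4-dione F8.
- The Cs2CO3/MeCN cascade of step 8, helped by the more electrophilic 4-acetoxyaryl ketone, gives (3R,4R)-4,7-bis(4-acetoxyphenyl)-4,6-dimethoxy-1-oxaspiro[2.4]hept-6-en-5-one F9.
- NH4OAc in aqueous methanol removes the aryl acetates at neutral pH to give 18.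

## Further compounds

F1 | step 7 | 1-[4-(tert-butyldimethylsilyloxy)phenyl]-1,3-dimethoxypropan-2-one (racemic) | COCC(=O)C(OC)c1ccc(O[Si](C)(C)C(C)(C)C)cc1
F2 | step 7 | tert-butyl{4-[1,3-dimethoxy-2-(trimethylsilyloxy)prop-1-en-1-yl]phenoxy}dimethylsilane (alkene geometry not fixed) | COCC(O[Si](C)(C)C)=C(OC)c1ccc(O[Si](C)(C)C(C)(C)C)cc1
F3 | step 7 | (2R,3R)-2-(chloromethyl)-3,5-dimethoxy-1,3-bis[4-(tert-butyldimethylsilyloxy)phenyl]-2-(trimethylsilyloxy)pentane-1,4-dione | O=C(c1ccc(O[Si](C)(C)C(C)(C)C)cc1)[C@@](O[Si](C)(C)C)(CCl)[C@](OC)(c1ccc(O[Si](C)(C)C(C)(C)C)cc1)C(=O)COC
F4 | step 8 | (4S,5R)-4-(chloromethyl)-2,5-dimethoxy-3,5-bis[4-(tert-butyldimethylsilyloxy)phenyl]-4-(trimethylsilyloxy)cyclopent-2-en-1-one | COC1=C(c2ccc(O[Si](C)(C)C(C)(C)C)cc2)[C@@](O[Si](C)(C)C)(CCl)[C@](OC)(c2ccc(O[Si](C)(C)C(C)(C)C)cc2)C1=O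
F5 | step 6 | 1-chloro-3-[4-(tert-butyldimethylsilyloxy)phenyl]propan-2-ol (racemic) | OC(CCl)Cc1ccc(O[Si](C)(C)C(C)(C)C)cc1
F6 | step 6 | 1-chloro-3-[4-(tert-butyldimethylsilyloxy)phenyl]propan-2-one | O=C(CCl)Cc1ccc(O[Si](C)(C)C(C)(C)C)cc1
F7 | step 9 | (2R,3R)-2-(chloromethyl)-2-hydroxy-1,3-bis(4-hydroxyphenyl)-3,5-dimethoxypentane-1,4-dione | O=C(c1ccc(O)cc1)[C@@](O)(CCl)[C@](OC)(c1ccc(O)cc1)C(=O)COC
F8 | step 9 | (2R,3R)-1,3-bis(4-acetoxyphenyl)-2-(chloromethyl)-2-hydroxy-3,5-dimethoxypentane-1,4-dione | O=C(c1ccc(OC(C)=O)cc1)[C@@](O)(CCl)[C@](OC)(c1ccc(OC(C)=O)cc1)C(=O)COC
F9 | step 9 | (3R,4R)-4,7-bis(4-acetoxyphenyl)-4,6-dimethoxy-1-oxaspiro[2.4]hept-6-en-5-one | COC1=C(c2ccc(OC(C)=O)cc2)[C@@]2(CO2)[C@](OC)(c2ccc(OC(C)=O)cc2)C1=O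
A1 | alternative 1 | methyl (1S,5R)-1-hydroxy-3,5-dimethoxy-4-oxo-2,5-bis[4-(prop-2-en-1-yloxy)phenyl]cyclopent-2-ene-1-carboxylate | COC1=C(c2ccc(OCC=C)cc2)[C@@](O)(C(=O)OC)[C@](OC)(c2ccc(OCC=C)cc2)C1=O
A2 | alternative 1 | (3S)-3,5-dimethoxy-3,6-bis[4-(prop-2-en-1-yloxy)phenyl]cyclohex-5-ene-1,2,4-trione | COC1=C(c2ccc(OCC=C)cc2)C(=O)C(=O)[C@](OC)(c2ccc(OCC=C)cc2)C1=O
A3 | alternative 2 | [(2R,3R)-3-(3-methoxyprop-1-en-2-yl)-2-{1-[4-(tert-butyldimethylsilyloxy)phenyl]ethenyl}-3-[4-(tert-butyldimethylsilyloxy)phenyl]oxiran-2-yl]methanol | C=C(c1ccc(O[Si](C)(C)C(C)(C)C)cc1)[C@]2(CO)O[C@]2(c1ccc(O[Si](C)(C)C(C)(C)C)cc1)C(=C)COC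
A4 | alternative 2 | (2E)-4-(methoxymethyl)-2-{1-[4-(tert-butyldimethylsilyloxy)phenyl]ethenyl}-3-[4-(tert-butyldimethylsilyloxy)phenyl]penta-2,4-dien-1-ol | C=C(c1ccc(O[Si](C)(C)C(C)(C)C)cc1)/C(CO)=C(c1ccc(O[Si](C)(C)C(C)(C)C)cc1)\C(=C)COC
A5 | alternative 3 | 3-[4-(tert-butyldimethylsilyloxy)phenyl]-2-methoxy-4-methylidenecyclopent-2-en-1-one | COC1=C(c2ccc(O[Si](C)(C)C(C)(C)C)cc2)C(=C)CC1=O
A6 | alternative 3 | tert-butyl[4-(methoxyethynyl)phenoxy]dimethylsilane | COC#Cc1ccc(O[Si](C)(C)C(C)(C)C)cc1
A7 | alternative 3 | propadiene | C=C=C
A8 | alternative 3 | carbon monoxide | [C-]#[O+]
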